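**Retrosynthetic overview**

1. Target 21 ⇐ 20 (three MOM ethers removed) ⇐ one-carbon ring contraction of the seven-membered 3-methyl-2,5-dihydro-1-benzoxepine ring fused to ring B in 17; the pyran ring is made last and never closed directly.
2. Enabling feature: in 17 the oxepine CH2 at C-5 is benzylic to ring B and allylic to the C-3=C-4 ring alkene, and lies 1,4 to the allylic aryl ether bond O-1–C-2. The cis ring alkene becomes a Z-diene, the freed phenol O–H feeds a [1,7]-H shift and an oxa-6π closure, and the O–CH2 carbon ends as the second methyl group.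
3. 17 ⇐ ring-closing metathesis of O-methallyl/C-prenyl compound 16. The C-2' prenyl and C-6' 1,1-dimethylallyl groups ⇐ two successive Claisen rearrangements of 3'-O-(1,1-dimethylallyl) ethers (ortho, then para through a dienone with two identical prenyl groups). The 8-prenyl group ⇐ Claisen–Cope shift of the 5-O-prenyl ether.
4. Flavonol (ring C) ⇐ Algar–Flynn–Oyamada oxidation of chalcone 7 ⇐ Claisen–Schmidt condensation of aldehyde 3 (from 3,4-dihydroxybenzaldehyde) with acetophenone 6 (from 2,4,6-trihydroxyacetophenone).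
5. Ring order: rings A and B are bought; ring C; oxepine on ring B; contraction to the pyran.

Key step: step 13

Assumption: methyl 2-methylbut-3-en-2-yl carbonate is treated as a stock reagent (otherwise one operation from 2-methylbut-3-en-2-ol and methyl chloroformate).

**Route**

Step 1
Reactants: 1 3,4-dihydroxybenzaldehyde
Product: 2 3-hydroxy-4-(methoxymethoxy)benzaldehyde
Conditions: MOMCl (1.05 equiv), K2CO3, acetone, 0 °C to rt
Reagents that add atoms: chloromethyl methyl ether, COCCl
Why: Williamson-type O-alkylation in which the 4-OH, para to the formyl group and therefore the more acidic phenol, should be ionised and alkylated first by the weak base.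

Step 2
Reactants: 2 3-hydroxy-4-(methoxymethoxy)benzaldehyde
Product: 3 4-(methoxymethoxy)-3-[(2-methylbut-3-en-2-yl)oxy]benzaldehyde
Conditions: methyl 2-methylbut-3-en-2-yl carbonate, Pd(PPh3)4 (5 mol %), THF, rt
Reagents that add atoms: methyl 2-methylbut-3-en-2-yl carbonate, COC(=O)OC(C)(C)C=C
Why: Tsuji–Trost O-allylation in which the phenol should attack the 1,1-dimethyl-π-allylpalladium complex at its more substituted terminus under kinetic control, giving the tertiary allyl aryl ether that also protects O-3' until the Claisen step.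

Step 3
Reactants: 4 1-(2,4,6-trihydroxyphenyl)ethan-1-one
Product: 5 1-[2,6-dihydroxy-4-(methoxymethoxy)phenyl]ethan-1-one
Conditions: MOMCl (1.0 equiv), K2CO3, acetone, 0 °C to rt
Reagents that add atoms: chloromethyl methyl ether, COCCl
Why: Williamson O-alkylation that should be selective for the 4-OH because both ortho hydroxyls are held in hydrogen bonds to the acetyl carbonyl.

Step 4
Reactants: 5 1-[2,6-dihydroxy-4-(methoxymethoxy)phenyl]ethan-1-one
Product: 6 1-[2-hydroxy-4-(methoxymethoxy)-6-[(3-methylbut-2-en-1-yl)oxy]phenyl]ethan-1-one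
Conditions: prenyl bromide (1.05 equiv), K2CO3, acetone, reflux
Reagents that add atoms: 1-bromo-3-methylbut-2-ene, CC(C)=CCBr
Why: Williamson O-alkylation of one of the two equivalent chelated hydroxyls, after which the remaining hydroxyl stays hydrogen-bonded to the ketone and should resist a second alkylation.

Step 5
Reactants: 3 4-(methoxymethoxy)-3-[(2-methylbut-3-en-2-yl)oxy]benzaldehyde; 6 1-[2-hydroxy-4-(methoxymethoxy)-6-[(3-methylbut-2-en-1-yl)oxy]phenyl]ethan-1-one
Product: 7 (E)-1-[2-hydroxy-4-(methoxymethoxy)-6-[(3-methylbut-2-en-1-yl)oxy]phenyl]-3-[4-(methoxymethoxy)-3-[(2-methylbut-3-en-2-yl)oxy]phenyl]prop-2-en-1-one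
Conditions: KOH, EtOH/H2O, rt
Reagents that add atoms: none
Why: Claisen–Schmidt aldol condensation of the methyl ketone enolate with the non-enolisable and still unhindered aldehyde, with E1cB dehydration expected to give the thermodynamically favoured E enone.

Step 6
Reactants: 7 (E)-1-[2-hydroxy-4-(methoxymethoxy)-6-[(3-methylbut-2-en-1-yl)oxy]phenyl]-3-[4-(methoxymethoxy)-3-[(2-methylbut-3-en-2-yl)oxy]phenyl]prop-2-en-1-one
Product: 9 3-hydroxy-7-(methoxymethoxy)-2-[4-(methoxymethoxy)-3-[(2-methylbut-3-en-2-yl)oxy]phenyl]-5-[(3-methylbut-2-en-1-yl)oxy]-4H-chromen-4-one, via trans-dihydroflavonol 8 (not isolated)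
Conditions: H2O2 (30% aq), NaOH, MeOH, 0 °C to rt
Reagents that add atoms: hydrogen peroxide, OO
Why: Algar–Flynn–Oyamada oxidation in which alkaline peroxide should oxygenate the enone while the 2'-phenoxide closes ring C to the racemic trans-dihydroflavonol 8, whose two stereocentres are erased when a second equivalent of peroxide dehydrogenates it to the flavonol.

Step 7
Reactants: 9 3-hydroxy-7-(methoxymethoxy)-2-[4-(methoxymethoxy)-3-[(2-methylbut-3-en-2-yl)oxy]phenyl]-5-[(3-methylbut-2-en-1-yl)oxy]-4H-chromen-4-one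
Product: 10 3,7-bis(methoxymethoxy)-2-[4-(methoxymethoxy)-3-[(2-methylbut-3-en-2-yl)oxy]phenyl]-5-[(3-methylbut-2-en-1-yl)oxy]-4H-chromen-4-one
Conditions: MOMCl, K2CO3, acetone, 50 °C
Reagents that add atoms: chloromethyl methyl ether, COCCl
Why: Williamson O-alkylation of the only free hydroxyl, the acidic 3-OH, so that it cannot compete in the later etherifications of ring B.

Step 8
Reactants: 10 3,7-bis(methoxymethoxy)-2-[4-(methoxymethoxy)-3-[(2-methylbut-3-en-2-yl)oxy]phenyl]-5-[(3-methylbut-2-en-1-yl)oxy]-4H-chromen-4-one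
Product: 12 5-hydroxy-2-[3-hydroxy-4-(methoxymethoxy)-2-(3-methylbut-2-en-1-yl)phenyl]-3,7-bis(methoxymethoxy)-8-(3-methylbut-2-en-1-yl)-4H-chromen-4-one, via 8-prenyl-5-hydroxyflavone 11 (not isolated)
Conditions: Eu(fod)3 (10 mol %), NaHCO3, PhCl, 85 °C then 130 °C
Reagents that add atoms: none
Why: Two aromatic Claisen rearrangements in one pot, in which europium chelation between the 4-carbonyl and O-5 should drive the [3,3] shift of the prenyl ether to C-6 and the following Cope shift to C-8 (para-Claisen–Cope, intermediate 11), and at the higher temperature the 1,1-dimethylallyl ether of ring B should undergo the ortho-Claisen rearrangement to its only free ortho position C-2', which delivers the unbranched prenyl group.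

Step 9
Reactants: 12 5-hydroxy-2-[3-hydroxy-4-(methoxymethoxy)-2-(3-methylbut-2-en-1-yl)phenyl]-3,7-bis(methoxymethoxy)-8-(3-methylbut-2-en-1-yl)-4H-chromen-4-one
Product: 13 5-hydroxy-3,7-bis(methoxymethoxy)-2-[4-(methoxymethoxy)-2-(3-methylbut-2-en-1-yl)-3-[(2-methylbut-3-en-2-yl)oxy]phenyl]-8-(3-methylbut-2-en-1-yl)-4H-chromen-4-one
Conditions: methyl 2-methylbut-3-en-2-yl carbonate, Pd(PPh3)4 (5 mol %), THF, rt
Reagents that add atoms: methyl 2-methylbut-3-en-2-yl carbonate, COC(=O)OC(C)(C)C=C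
Why: Tsuji–Trost O-allylation as in step 2, expected to be chemoselective for the free 3'-OH because the 5-OH is locked in a hydrogen bond to the 4-carbonyl.

Step 10
Reactants: 13 5-hydroxy-3,7-bis(methoxymethoxy)-2-[4-(methoxymethoxy)-2-(3-methylbut-2-en-1-yl)-3-[(2-methylbut-3-en-2-yl)oxy]phenyl]-8-(3-methylbut-2-en-1-yl)-4H-chromen-4-one
Product: 15 5-hydroxy-2-[3-hydroxy-4-(methoxymethoxy)-2-(3-methylbut-2-en-1-yl)-6-(2-methylbut-3-en-2-yl)phenyl]-3,7-bis(methoxymethoxy)-8-(3-methylbut-2-en-1-yl)-4H-chromen-4-one, via ortho-dienone 14 (not isolated)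
Conditions: o-xylene, 140 °C
Reagents that add atoms: none
Why: para-Claisen rearrangement in which, with both ortho positions substituted, the [3,3] shift should give the non-enolisable dienone 14, and a Cope shift of either of its two identical prenyl groups then places the 1,1-dimethylallyl group at C-6' before tautomerisation restores the phenol.

Step 11
Reactants: 15 5-hydroxy-2-[3-hydroxy-4-(methoxymethoxy)-2-(3-methylbut-2-en-1-yl)-6-(2-methylbut-3-en-2-yl)phenyl]-3,7-bis(methoxymethoxy)-8-(3-methylbut-2-en-1-yl)-4H-chromen-4-one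
Product: 16 5-hydroxy-3,7-bis(methoxymethoxy)-2-[4-(methoxymethoxy)-3-[(2-methylprop-2-en-1-yl)oxy]-2-(3-methylbut-2-en-1-yl)-6-(2-methylbut-3-en-2-yl)phenyl]-8-(3-methylbut-2-en-1-yl)-4H-chromen-4-one
Conditions: 3-chloro-2-methylprop-1-ene, K2CO3, KI (cat.), DMF, 60 °C
Reagents that add atoms: 3-chloro-2-methylprop-1-ene, CC(=C)CCl
Why: Williamson O-alkylation of the 3'-OH, again expected to be selective over the chelated 5-OH under mild carbonate conditions.

Step 12
Reactants: 16 5-hydroxy-3,7-bis(methoxymethoxy)-2-[4-(methoxymethoxy)-3-[(2-methylprop-2-en-1-yl)oxy]-2-(3-methylbut-2-en-1-yl)-6-(2-methylbut-3-en-2-yl)phenyl]-8-(3-methylbut-2-en-1-yl)-4H-chromen-4-one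
Product: 17 5-hydroxy-3,7-bis(methoxymethoxy)-2-[9-(methoxymethoxy)-3-methyl-7-(2-methylbut-3-en-2-yl)-2,5-dihydro-1-benzoxepin-6-yl]-8-(3-methylbut-2-en-1-yl)-4H-chromen-4-one
Conditions: second-generation Grubbs catalyst RuCl2(=CHPh)(H2IMes)(PCy3) (10 mol %), PhMe, 80 °C
Reagents that add atoms: none
Why: Ring-closing olefin metathesis between the methallyl ether and the ortho prenyl group should close the seven-membered ring with loss of 2-methylpropene, the cis trisubstituted alkene being the only geometry possible in this ring, while the other prenyl group and the neopentyl-type vinyl group have no partner within reach for ring closure.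

Step 13
Reactants: 17 5-hydroxy-3,7-bis(methoxymethoxy)-2-[9-(methoxymethoxy)-3-methyl-7-(2-methylbut-3-en-2-yl)-2,5-dihydro-1-benzoxepin-6-yl]-8-(3-methylbut-2-en-1-yl)-4H-chromen-4-one
Product: 20 5-hydroxy-3,7-bis(methoxymethoxy)-2-[8-(methoxymethoxy)-2,2-dimethyl-6-(2-methylbut-3-en-2-yl)-2H-chromen-5-yl]-8-(3-methylbut-2-en-1-yl)-4H-chromen-4-one, via Z-dienylphenol 18 (not isolated), via ortho-quinone methide 19 (not isolated)
Conditions: KOt-Bu (4 equiv), DMSO, rt; then AcOH; PhMe, 60 °C
Reagents that add atoms: none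
Why: Proposed new method: tert-butoxide in DMSO should remove a proton from the ring CH2 at C-5 of the oxepine, the only C–H that is both benzylic to ring B and allylic, and the delocalised carbanion should expel the ring B aryloxide from C-2 in an E1cB 1,4-elimination that opens the seven-membered ring to the (Z)-3-methylbuta-1,3-dienyl phenoxide, the Z geometry being inherited from the cis ring alkene. After protonation to 18, a thermal [1,7]-sigmatropic hydrogen shift from the phenol O–H to the terminal CH2 (the former ring C-2, which thus becomes the second methyl group) should give ortho-quinone methide 19, and this closes the pyran ring by a thermal disrotatory oxa-6π electrocyclisation between the quinone methide oxygen and the dimethyl-substituted terminus, which restores the aromaticity of ring B. The closest known reaction types are the Z-selective base-induced 1,4-eliminative ring opening of cyclic allylic ethers and sulfones (5,6-dihydro-2H-pyrans, 3-sulfolenes) and the thermal conversion of (Z)-ortho-butadienylphenols into 2H-chromenes by [1,7]-hydrogen shift and electrocyclisation; their combination into a one-carbon ring contraction of a benzoxepine is the new element. No stereocentre is formed, because the new quaternary carbon carries two methyl groups. The step needs site-selective deprotonation and a Z-diene: the first is secured by the double activation of the oxepine CH2 while ring A is present as its 5-phenoxide (which also shields the pyranone from nucleophiles and its prenyl CH2 from deprotonation), the second by the ring itself, and the 1,4-placement of the leaving aryloxide makes the elimination irreversible so that simple alkene migration should not be the final outcome.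

Step 14
Reactants: 20 5-hydroxy-3,7-bis(methoxymethoxy)-2-[8-(methoxymethoxy)-2,2-dimethyl-6-(2-methylbut-3-en-2-yl)-2H-chromen-5-yl]-8-(3-methylbut-2-en-1-yl)-4H-chromen-4-one
Product: 21 3,5,7-trihydroxy-2-[8-hydroxy-2,2-dimethyl-6-(2-methylbut-3-en-2-yl)-2H-chromen-5-yl]-8-(3-methylbut-2-en-1-yl)-4H-chromen-4-one
Conditions: HCl (3 M aq), MeOH, 40 °C
Reagents that add atoms: none
Why: Acid-catalysed acetal exchange should remove the three methoxymethyl ethers as dimethoxymethane under conditions mild enough to leave the chromene and both prenyl-type side chains intact.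

**Compound list**

1 | 3,4-dihydroxybenzaldehyde | O=Cc1ccc(O)c(O)c1 | starting material
2 | 3-hydroxy-4-(methoxymethoxy)benzaldehyde | O=Cc1ccc(OCOC)c(O)c1 | intermediate
3 | 4-(methoxymethoxy)-3-[(2-methylbut-3-en-2-yl)oxy]benzaldehyde | O=Cc1ccc(OCOC)c(OC(C)(C)C=C)c1 | intermediate
4 | 1-(2,4,6-trihydroxyphenyl)ethan-1-one | CC(=O)c1c(O)cc(O)cc1O | starting material
5 | 1-[2,6-dihydroxy-4-(methoxymethoxy)phenyl]ethan-1-one | CC(=O)c1c(O)cc(OCOC)cc1O | intermediate
6 | 1-[2-hydroxy-4-(methoxymethoxy)-6-[(3-methylbut-2-en-1-yl)oxy]phenyl]ethan-1-one | CC(=O)c1c(O)cc(OCOC)cc1OCC=C(C)C | intermediate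
7 | (E)-1-[2-hydroxy-4-(methoxymethoxy)-6-[(3-methylbut-2-en-1-yl)oxy]phenyl]-3-[4-(methoxymethoxy)-3-[(2-methylbut-3-en-2-yl)oxy]phenyl]prop-2-en-1-one | O=C(/C=C/c1ccc(OCOC)c(OC(C)(C)C=C)c1)c1c(O)cc(OCOC)cc1OCC=C(C)C | intermediate
8 | racemic trans-(2R*,3R*)-3-hydroxy-7-(methoxymethoxy)-2-[4-(methoxymethoxy)-3-[(2-methylbut-3-en-2-yl)oxy]phenyl]-5-[(3-methylbut-2-en-1-yl)oxy]chroman-4-one (one enantiomer drawn) | O=C1[C@@H](O)[C@H](c2ccc(OCOC)c(OC(C)(C)C=C)c2)Oc2cc(OCOC)cc(OCC=C(C)C)c12 | intermediate (not isolated)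
9 | 3-hydroxy-7-(methoxymethoxy)-2-[4-(methoxymethoxy)-3-[(2-methylbut-3-en-2-yl)oxy]phenyl]-5-[(3-methylbut-2-en-1-yl)oxy]-4H-chromen-4-one | O=c1c(O)c(-c2ccc(OCOC)c(OC(C)(C)C=C)c2)oc2cc(OCOC)cc(OCC=C(C)C)c12 | intermediate
10 | 3,7-bis(methoxymethoxy)-2-[4-(methoxymethoxy)-3-[(2-methylbut-3-en-2-yl)oxy]phenyl]-5-[(3-methylbut-2-en-1-yl)oxy]-4H-chromen-4-one | O=c1c(OCOC)c(-c2ccc(OCOC)c(OC(C)(C)C=C)c2)oc2cc(OCOC)cc(OCC=C(C)C)c12 | intermediate
11 | 5-hydroxy-3,7-bis(methoxymethoxy)-2-[4-(methoxymethoxy)-3-[(2-methylbut-3-en-2-yl)oxy]phenyl]-8-(3-methylbut-2-en-1-yl)-4H-chromen-4-one | O=c1c(OCOC)c(-c2ccc(OCOC)c(OC(C)(C)C=C)c2)oc2c(CC=C(C)C)c(OCOC)cc(O)c12 | intermediate (not isolated)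
12 | 5-hydroxy-2-[3-hydroxy-4-(methoxymethoxy)-2-(3-methylbut-2-en-1-yl)phenyl]-3,7-bis(methoxymethoxy)-8-(3-methylbut-2-en-1-yl)-4H-chromen-4-one | O=c1c(OCOC)c(-c2c(CC=C(C)C)c(O)c(OCOC)cc2)oc2c(CC=C(C)C)c(OCOC)cc(O)c12 | intermediate
13 | 5-hydroxy-3,7-bis(methoxymethoxy)-2-[4-(methoxymethoxy)-2-(3-methylbut-2-en-1-yl)-3-[(2-methylbut-3-en-2-yl)oxy]phenyl]-8-(3-methylbut-2-en-1-yl)-4H-chromen-4-one | O=c1c(OCOC)c(-c2c(CC=C(C)C)c(OC(C)(C)C=C)c(OCOC)cc2)oc2c(CC=C(C)C)c(OCOC)cc(O)c12 | intermediate
14 | 5-hydroxy-3,7-bis(methoxymethoxy)-2-[4-(methoxymethoxy)-6,6-bis(3-methylbut-2-en-1-yl)-5-oxocyclohexa-1,3-dien-1-yl]-8-(3-methylbut-2-en-1-yl)-4H-chromen-4-one | O=c1c(OCOC)c(C2=CC=C(OCOC)C(=O)C2(CC=C(C)C)CC=C(C)C)oc2c(CC=C(C)C)c(OCOC)cc(O)c12 | intermediate (not isolated)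
15 | 5-hydroxy-2-[3-hydroxy-4-(methoxymethoxy)-2-(3-methylbut-2-en-1-yl)-6-(2-methylbut-3-en-2-yl)phenyl]-3,7-bis(methoxymethoxy)-8-(3-methylbut-2-en-1-yl)-4H-chromen-4-one | O=c1c(OCOC)c(-c2c(CC=C(C)C)c(O)c(OCOC)cc2C(C)(C)C=C)oc2c(CC=C(C)C)c(OCOC)cc(O)c12 | intermediate
16 | 5-hydroxy-3,7-bis(methoxymethoxy)-2-[4-(methoxymethoxy)-3-[(2-methylprop-2-en-1-yl)oxy]-2-(3-methylbut-2-en-1-yl)-6-(2-methylbut-3-en-2-yl)phenyl]-8-(3-methylbut-2-en-1-yl)-4H-chromen-4-one | O=c1c(OCOC)c(-c2c(CC=C(C)C)c(OCC(C)=C)c(OCOC)cc2C(C)(C)C=C)oc2c(CC=C(C)C)c(OCOC)cc(O)c12 | intermediate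
17 | 5-hydroxy-3,7-bis(methoxymethoxy)-2-[9-(methoxymethoxy)-3-methyl-7-(2-methylbut-3-en-2-yl)-2,5-dihydro-1-benzoxepin-6-yl]-8-(3-methylbut-2-en-1-yl)-4H-chromen-4-one | O=c1c(OCOC)c(-c2c3CC=C(C)COc3c(OCOC)cc2C(C)(C)C=C)oc2c(CC=C(C)C)c(OCOC)cc(O)c12 | intermediate
18 | 5-hydroxy-2-[3-hydroxy-4-(methoxymethoxy)-2-[(1Z)-3-methylbuta-1,3-dien-1-yl]-6-(2-methylbut-3-en-2-yl)phenyl]-3,7-bis(methoxymethoxy)-8-(3-methylbut-2-en-1-yl)-4H-chromen-4-one | O=c1c(OCOC)c(-c2c(/C=C\C(C)=C)c(O)c(OCOC)cc2C(C)(C)C=C)oc2c(CC=C(C)C)c(OCOC)cc(O)c12 | intermediate (not isolated)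
19 | 5-hydroxy-3,7-bis(methoxymethoxy)-2-[(6Z)-4-(methoxymethoxy)-6-(3-methylbut-2-en-1-ylidene)-2-(2-methylbut-3-en-2-yl)-5-oxocyclohexa-1,3-dien-1-yl]-8-(3-methylbut-2-en-1-yl)-4H-chromen-4-one (vinyl group syn to the ring carbonyl) | O=c1c(OCOC)c(C2=C(C(C)(C)C=C)C=C(OCOC)C(=O)/C2=C\C=C(C)C)oc2c(CC=C(C)C)c(OCOC)cc(O)c12 | intermediate (not isolated)
20 | 5-hydroxy-3,7-bis(methoxymethoxy)-2-[8-(methoxymethoxy)-2,2-dimethyl-6-(2-methylbut-3-en-2-yl)-2H-chromen-5-yl]-8-(3-methylbut-2-en-1-yl)-4H-chromen-4-one | O=c1c(OCOC)c(-c2c3C=CC(C)(C)Oc3c(OCOC)cc2C(C)(C)C=C)oc2c(CC=C(C)C)c(OCOC)cc(O)c12 | intermediate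
21 | 3,5,7-trihydroxy-2-[8-hydroxy-2,2-dimethyl-6-(2-methylbut-3-en-2-yl)-2H-chromen-5-yl]-8-(3-methylbut-2-en-1-yl)-4H-chromen-4-one | O=c1c(O)c(-c2c3C=CC(C)(C)Oc3c(O)cc2C(C)(C)C=C)oc2c(CC=C(C)C)c(O)cc(O)c12 | target

**Step count and risks**

Total step count: 14. Longest linear sequence: 12 steps (steps 1–2 or 3–4, then 5–14).

Steps most likely to fail:

1. Step 13 (Proposed new method). Proton abstraction at the oxepine CH2 may be too slow compared with attack of the base on the pyranone, or reversible reprotonation may only move the ring alkene into conjugation with ring B without expelling the aryloxide; the diene may also isomerise before the [1,7]-hydrogen shift. Fallback: the seven-membered ring is abandoned and the route sets out again from ortho-prenylphenol 15. DDQ in benzene at reflux should abstract hydride from the benzylic and allylic CH2 of the 2'-prenyl group (the known dehydrogenative cyclisation of ortho-prenylphenols) and give the same ortho-quinone methide 19, which electrocyclises to 20, where the route is rejoined; no new compound is made (F0).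

2. Step 12. Initiation has to occur at a trisubstituted or a 1,1-disubstituted alkene, so the metathesis may stall, or the ruthenium carbene may be diverted into cross-metathesis of the other prenyl group. Fallback: from 15, selenoetherification with PhSeCl (CH2Cl2, −78 °C) should give, by Markovnikov 6-endo attack of the 3'-OH on the seleniranium ion of the adjacent prenyl group, the racemic 3-(phenylselanyl)chroman 5-hydroxy-3,7-bis(methoxymethoxy)-2-[8-(methoxymethoxy)-2,2-dimethyl-6-(2-methylbut-3-en-2-yl)-3-(phenylselanyl)-3,4-dihydro-2H-chromen-5-yl]-8-(3-methylbut-2-en-1-yl)-4H-chromen-4-one F1. Oxidation with H2O2 (THF, 0 °C to rt) and syn-elimination of the selenoxide toward C-4, the only carbon with a β-hydrogen, then gives 20, where the route is rejoined.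

3. Step 9. The phenol is flanked by a prenyl group and a MOM ether, so O-allylation may be slow, and the π-allyl complex may be captured at its primary terminus to give the unbranched prenyl ether. Fallback: from 12, copper-catalysed propargylic substitution with 3-chloro-3-methylbut-1-yne (CuCl2 cat., DBU, MeCN, 0 °C), which tolerates hindered phenols, should give the propargyl ether 5-hydroxy-3,7-bis(methoxymethoxy)-2-[4-(methoxymethoxy)-2-(3-methylbut-2-en-1-yl)-3-[(2-methylbut-3-yn-2-yl)oxy]phenyl]-8-(3-methylbut-2-en-1-yl)-4H-chromen-4-one F2. Semihydrogenation (H2, Pd/CaCO3 poisoned with Pb(OAc)2, quinoline, EtOAc, rt) then gives 13, where the route is rejoined.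

**Further compounds**

F0 | step 13 | none | none
F1 | step 12 | 5-hydroxy-3,7-bis(methoxymethoxy)-2-[8-(methoxymethoxy)-2,2-dimethyl-6-(2-methylbut-3-en-2-yl)-3-(phenylselanyl)-3,4-dihydro-2H-chromen-5-yl]-8-(3-methylbut-2-en-1-yl)-4H-chromen-4-one (racemic) | O=c1c(OCOC)c(-c2c3CC([Se]c4ccccc4)C(C)(C)Oc3c(OCOC)cc2C(C)(C)C=C)oc2c(CC=C(C)C)c(OCOC)cc(O)c12
F2 | step 9 | 5-hydroxy-3,7-bis(methoxymethoxy)-2-[4-(methoxymethoxy)-2-(3-methylbut-2-en-1-yl)-3-[(2-methylbut-3-yn-2-yl)oxy]phenyl]-8-(3-methylbut-2-en-1-yl)-4H-chromen-4-one | O=c1c(OCOC)c(-c2c(CC=C(C)C)c(OC(C)(C)C#C)c(OCOC)cc2)oc2c(CC=C(C)C)c(OCOC)cc(O)c12
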